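## Analysis of the target

Compound 27 is a flavone: rings A and C form the 4H-chromen-4-one and ring B is the aryl group on C2. The C2′ oxygen of ring B is tied back to C3 through C2″H–C1″H2, so a seven-membered dihydrooxepine (ring D) is fused to rings B and C. Positions are numbered as in a flavone; the bridge carbons are C1″ (CH2 on C3), C2″ (O–CH) and C3″ (the CMe2 carbon on C2″).

C2″ is the only stereocentre. It is (S), it is an aryl alkyl ether carbon and it carries the 2-hydroperoxypropan-2-yl group, so nothing in the molecule can relay configuration to it; it has to be brought in and then left untouched.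

Ring A is fully differentiated: a chelated C5 hydroxyl, an (E)-3-methylbut-1-enyl group on C6 between two oxygens, and a methyl ether on C7. Ring B carries a free C4′ hydroxyl.

The tertiary hydroperoxide is the most fragile group (phosphines, iodide, sulfides, low-valent metals and hydrogenation destroy it). The styrene-type double bond excludes hydrogenolysis and strong acid, and C2 of the pyranone is open to nucleophiles.

The hard part is ring D: an aryl–oxygen bond to a secondary carbon flanked by a fully substituted carbon must be closed into a medium ring without loss of configuration. Substitution at C2″ is therefore unattractive.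

The route rests on one structural fact: C2′ is ortho to C1′, and C1′ is bonded to C2. The unit C2=C3–C4=O is a vinylogous acceptor for ring B, so an anionic adduct at C2′ is stabilised. The C2′–O bond can then be made at the aryl carbon, while the C2″–O bond is taken intact from a chiral-pool alcohol.

## Retrosynthetic reasoning

**Hydroperoxide and end game (27 ⇒ 23).** The O–O–H group cannot be carried through organometallic or Lewis-acid steps, so it is introduced last. The two Si–O bonds of 26 (peroxide oxygen and C4′ oxygen) are cut in one non-reductive fluoride treatment. The C3″–O bond of 26 is cut next: Markovnikov addition of hydrogen and a silylperoxy group across the isopropenyl group of 25 places the peroxide on a carbon with two methyl groups, so no stereochemical question arises. The alkene 25 comes from the tertiary carbinol 24 by dehydration, and 24 from 23 by cleavage of the C5 O–CH3 bond. Demethylation is placed before dehydration because a Lewis acid could ionise the allylic aryl ether of 25, and before peroxidation because iodide reduces peroxides.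

**Ring D (23 ⇒ 22).** The C2′–O bond is cut. Cutting C2″–O instead would require substitution with inversion at a carbinol carbon next to a quaternary centre. Cutting a C–C bond of ring D would leave the ether to be made on an arene with no activating group. With the C2′–O cut, the precursor 22 is an ordinary 3-alkyl-2′-fluoroflavone with a free diol. The forward reaction must add the C2″ alkoxide to C2′ and expel fluoride, without touching the tertiary hydroxyl, C2 of the pyranone or the C4′ silyl ether.

**Pyranone (22 ⇒ 15 + 18).** The O1–C2 and C2–C3 bonds are cut in the Baker–Venkataraman sense, through diketone 21 and aryl ester 20. This takes ring B from a benzoic acid (18) that already has fluorine ortho to the carboxyl carbon. It makes the α-carbon of ketone 15 into C3, with the whole C1″–C3″ chain already attached. The diol is masked as an acetonide so that only the phenol is acylated; the acid that closes the pyranone also releases the diol.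

**Aryl ketone (15 ⇒ 11 + 5).** The C4–C4a bond is cut. The lactone carbonyl of 5 becomes C4, its α-carbon becomes C3, and its ring oxygen becomes the C2″ hydroxyl, so no bond to the stereocentre is ever broken. Arene 11 has a mirror plane through C1 and C4 of the ring; the two positions flanked by OMOM and OMe are equivalent, so ortho-lithiation has a single outcome (aryllithium 12). The forward reaction must stop at mono-addition (13). A short acid treatment then frees the phenol and the diol (14) before acetonide formation.

**Chiral fragment (5 ⇒ 1).** The two C3″–CH3 bonds are cut. The carboxyl carbon of the glutamic-acid-derived lactone acid 1 becomes C3″ through ester 2 and carbinol lactone 4. The tertiary hydroxyl is silylated (5) so that it does not quench 12.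

**Alkenyl arene (11 ⇒ 7 + 8).** The C=C bond is cut to aldehyde 7 (from 6 by protection) and phosphonium salt 8. The non-stabilised ylide 9 gives mainly the (Z)-alkene 10, so an equilibration to the (E)-alkene 11 is built into the same step.

**Ring B acid (18 ⇒ 16).** Only the O–Si bond is cut; 16 supplies fluorine and the C4′ oxygen in the right positions.

## Alternatives that were turned down

**Alternative 1:** Ring A is disconnected at C4a–C5, C5–C6, C7–C8 and C8–C8a. In the forward sense, diazo ketone A2 (a 6-diazoacetyl-4-pyranone that already carries rings B and D) is irradiated to give a vinylketene by Wolff rearrangement. The ketene adds to ynol ether A3 in a [2+2] sense; heating then opens the cyclobutenone, closes the six-membered ring and tautomerises to phenol A1.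
- For: one operation gives a fully substituted ring A with regiochemistry set by the polarity of A3. The C5 hydroxyl arrives free and the C7 oxygen methylated, so no selective demethylation is needed. A1 has the constitution of compound 25, two steps from the target. On oxygen differentiation of ring A this alternative is stronger than the chosen route.
- Against: A2 must already contain the oxepine, so the real problem of the target is not solved but moved to a less activated, less robust pyranone. The pyranone competes for the light. The thermal stage exposes an allyl aryl ether to heat. A3 is a volatile, acid-sensitive enyne that needs its own synthesis. The most advanced intermediate is committed to the least predictable step.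
- Comparison: the chosen route buys ring A as an aldehyde, pays one chelation-controlled demethylation, and keeps the risk in a single bond formation.

**Alternative 2:** C1′–C2 and C2–C3 are cut, with C2 coming from carbon monoxide. In the forward sense, aryl bromide A5 undergoes oxidative addition to zerovalent palladium (Pd(dba)2/Xantphos), CO insertion, and acylation of the tethered ring-A ketone enolate. This closes ring D as the cyclic 1,3-diketone A4, which acid would dehydrate to the pyranone.
- For: two C–C bonds are made catalytically from a one-carbon feedstock. It avoids acyl transfer to an α-branched enolate, where it is at least as strong as the chosen route.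
- Against: direct α-arylation without CO would close a six-membered chroman and competes with the seven-membered acylation. The free ortho phenoxide and the diketonate product both bind palladium. Most seriously, the aryl ether of A5 must be made beforehand, either by inversion at the hindered C2″ carbinol or by substitution on a haloarene that has no activating group.
- Comparison: the chosen route makes that ether only after the chromone is in place as an activating group, and needs neither pressure equipment nor a transition metal for the ring closure.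

**Alternative 3:** Ring B is cut at C1′–C2′ and C5′–C6′ together with ring D. In the forward sense, 2-ethynylchromone A7 carries a 1-alkoxy-3-siloxydiene bound through the future ring-D oxygen. Heating gives an intramolecular Diels–Alder adduct, and DDQ dehydrogenates the cyclohexadiene to A6. A6 differs from compound 23 only by a triethylsilyl group on the C3″ oxygen.
- For: two rings form at once. The C2′–O bond exists from the start as an enol ether, so no aryl C–O bond formation is needed; on that point it is as strong as the chosen route. Regiochemistry is fixed by the tether.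
- Against: the cycloadduct has the ring-D alkoxy group on an sp3 carbon of a 1,4-cyclohexadiene. Its easiest aromatisation is loss of that alkoxide, which would cut ring D open, so DDQ must outrun elimination. The dienyl ether of a hindered secondary alcohol is hydrolytically labile. Ring B, a commercial benzoic acid in the chosen route, would be built from acyclic pieces over several steps.
- Comparison: the chosen route is shorter and its ring closure has no competing aromatisation pathway.

Key step: step 11

## Route

Step 1
Reactants: 1 (S)-5-oxotetrahydrofuran-2-carboxylic acid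
Product: 2 ethyl (S)-5-oxotetrahydrofuran-2-carboxylate
Conditions: EtOH (3 equiv), TsOH·H2O (cat.), toluene, reflux, Dean–Stark
Reagents that add atoms: ethanol, CCO
Why: Fischer esterification with azeotropic removal of water; any ring-opened hydroxy diester relactonises on concentration, and the stereocentre is not involved.

Step 2
Reactants: 2 ethyl (S)-5-oxotetrahydrofuran-2-carboxylate
Product: 4 (S)-5-(2-hydroxypropan-2-yl)dihydrofuran-2(3H)-one, via methyl ketone 3 (not isolated)
Conditions: MeMgBr (2.1 equiv, slow addition), THF, −78 → −40 °C; then aq. NH4Cl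
Reagents that add atoms: methylmagnesium bromide, C[Mg]Br
Why: Double Grignard addition to the exocyclic ester, which carries an α-oxygen and is more electrophilic than the lactone carbonyl; ketone 3 is more reactive still and is consumed as it forms. No bond to the stereocentre is broken.

Step 3
Reactants: 4 (S)-5-(2-hydroxypropan-2-yl)dihydrofuran-2(3H)-one
Product: 5 (S)-5-[2-(triethylsilyloxy)propan-2-yl]dihydrofuran-2(3H)-one
Conditions: Et3SiOTf, 2,6-lutidine, CH2Cl2, −78 → 0 °C
Reagents that add atoms: triethylsilyl trifluoromethanesulfonate, CC[Si](CC)(CC)OS(=O)(=O)C(F)(F)F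
Why: Silylation of a hindered tertiary alcohol with a silyl triflate; it removes the acidic proton that would otherwise quench the aryllithium in step 6.

Step 4
Reactants: 6 4-hydroxy-2,6-dimethoxybenzaldehyde
Product: 7 2,6-dimethoxy-4-(methoxymethoxy)benzaldehyde
Conditions: MOMCl, i-Pr2NEt, CH2Cl2, 0 °C → rt
Reagents that add atoms: chloromethyl methyl ether, COCCl
Why: O-alkylation of the phenol; the MOM ether keeps the aldehyde electrophilic for the Wittig reaction and later directs the lithiation.

Step 5
Reactants: 7 2,6-dimethoxy-4-(methoxymethoxy)benzaldehyde; 8 isobutyltriphenylphosphonium bromide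
Product: 11 1,3-dimethoxy-5-(methoxymethoxy)-2-[(E)-3-methylbut-1-en-1-yl]benzene, via ylide 9 (not isolated), via Z-alkene 10 (not isolated)
Conditions: 8, NaN(SiMe3)2, THF, 0 °C; then 7, −78 °C → rt; crude alkene, I2 (5 mol %), CH2Cl2, rt, daylight
Reagents that add atoms: none
Why: Wittig olefination with a non-stabilised ylide should give mainly the (Z)-alkene; reversible addition of iodine atoms then equilibrates it to the (E)-isomer, which is strongly favoured because the isopropyl group of 10 clashes with the two ortho methoxy groups.

Step 6
Reactants: 11 1,3-dimethoxy-5-(methoxymethoxy)-2-[(E)-3-methylbut-1-en-1-yl]benzene; 5 (S)-5-[2-(triethylsilyloxy)propan-2-yl]dihydrofuran-2(3H)-one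
Product: 13 (S)-1-{2,4-dimethoxy-6-(methoxymethoxy)-3-[(E)-3-methylbut-1-en-1-yl]phenyl}-4-hydroxy-5-methyl-5-(triethylsilyloxy)hexan-1-one, via aryllithium 12 (not isolated)
Conditions: 11, n-BuLi, THF, 0 °C; then 5, −78 °C; then AcOH (1 equiv), −78 °C
Reagents that add atoms: none
Why: Directed ortho-metalation at the position flanked by OMOM and OMe (the two such positions are equivalent by symmetry), then addition of the aryllithium to the lactone carbonyl. The tetrahedral lithium lactolate persists at −78 °C and collapses to the ketone only on protonation, which limits double addition. The ring O–C2″ bond is not broken, so the configuration is retained.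

Step 7
Reactants: 13 (S)-1-{2,4-dimethoxy-6-(methoxymethoxy)-3-[(E)-3-methylbut-1-en-1-yl]phenyl}-4-hydroxy-5-methyl-5-(triethylsilyloxy)hexan-1-one
Product: 15 1-{6-hydroxy-2,4-dimethoxy-3-[(E)-3-methylbut-1-en-1-yl]phenyl}-3-[(S)-2,2,5,5-tetramethyl-1,3-dioxolan-4-yl]propan-1-one, via triol 14 (not isolated)
Conditions: HCl (1 M in MeOH), rt; concentrate; then Me2C(OMe)2, acetone, PPTS (cat.), rt
Reagents that add atoms: 2,2-dimethoxypropane, COC(C)(C)OC
Why: Acid-catalysed acetal exchange removes the MOM group (activated by the ortho carbonyl) and solvolyses the tertiary silyl ether; the 1,2-diol then closes to the dioxolane, helped by the gem-dimethyl group. The free phenol is hydrogen-bonded to the ketone, which keeps the ketone open-chain and leaves the phenol unreacted.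

Step 8
Reactants: 16 2-fluoro-4-hydroxybenzoic acid
Product: 18 2-fluoro-4-(triisopropylsilyloxy)benzoic acid, via silyl ester 17 (not isolated)
Conditions: i-Pr3SiCl (2.2 equiv), imidazole, DMF, rt; then K2CO3, MeOH–THF–H2O, 0 °C; 1 M HCl to pH 3
Reagents that add atoms: chlorotriisopropylsilane, CC(C)[Si](Cl)(C(C)C)C(C)C
Why: Silylation of both acidic groups followed by selective hydrolysis; a silyl ester is far more labile than a hindered aryl silyl ether.

Step 9
Reactants: 18 2-fluoro-4-(triisopropylsilyloxy)benzoic acid; 15 1-{6-hydroxy-2,4-dimethoxy-3-[(E)-3-methylbut-1-en-1-yl]phenyl}-3-[(S)-2,2,5,5-tetramethyl-1,3-dioxolan-4-yl]propan-1-one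
Product: 20 3,5-dimethoxy-4-[(E)-3-methylbut-1-en-1-yl]-2-{3-[(S)-2,2,5,5-tetramethyl-1,3-dioxolan-4-yl]propanoyl}phenyl 2-fluoro-4-(triisopropylsilyloxy)benzoate, via acid chloride 19 (not isolated)
Conditions: 18, (COCl)2, DMF (cat.), CH2Cl2, 0 °C → rt; evaporate; then 15, Et3N, DMAP (cat.), CH2Cl2, 0 °C → rt
Reagents that add atoms: none
Why: Acylation of the phenol by an aroyl chloride under nucleophilic catalysis, the first stage of the Baker–Venkataraman sequence; the acetonide leaves the phenol as the only hydroxyl.

Step 10
Reactants: 20 3,5-dimethoxy-4-[(E)-3-methylbut-1-en-1-yl]-2-{3-[(S)-2,2,5,5-tetramethyl-1,3-dioxolan-4-yl]propanoyl}phenyl 2-fluoro-4-(triisopropylsilyloxy)benzoate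
Product: 22 3-[(S)-2,3-dihydroxy-3-methylbutyl]-2-[2-fluoro-4-(triisopropylsilyloxy)phenyl]-5,7-dimethoxy-6-[(E)-3-methylbut-1-en-1-yl]-4H-chromen-4-one, via 1,3-diketone 21 (not isolated)
Conditions: LiN(SiMe3)2 (2.5 equiv), THF, −78 → −20 °C; then 2 M aq. HCl–MeOH (1:4), 50 °C
Reagents that add atoms: none
Why: Baker–Venkataraman rearrangement: the ketone enolate attacks the aryl ester through a six-membered transition state, and formation of the diketonate drives the O→C acyl shift. In acid the phenol adds to the ring-B carbonyl and the hemiketal dehydrates to the 4H-chromen-4-one, while the same acid hydrolyses the acetonide. C2″ is not involved.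

Step 11
Reactants: 22 3-[(S)-2,3-dihydroxy-3-methylbutyl]-2-[2-fluoro-4-(triisopropylsilyloxy)phenyl]-5,7-dimethoxy-6-[(E)-3-methylbut-1-en-1-yl]-4H-chromen-4-one
Product: 23 dimethoxy oxepinoflavone carbinol
Conditions: KN(SiMe3)2 (1.2 equiv), THF, 0 °C → rt (40 °C if needed); then aq. NH4Cl
Reagents that add atoms: none
Why: The base deprotonates the diol and the secondary C2″ alkoxide adds to C2′ of ring B, ipso to fluorine; the negative charge of the adduct lies on C1′, C3′ and C5′ and is passed from C1′ through C2=C3 into the C4 carbonyl, after which fluoride is expelled (addition–elimination, SNAr). The closest known reaction type is the intramolecular etherification of ortho-fluoroaryl ketones and enones by tethered alkoxides. Ring D closes as a seven-membered ring by attack of the tethered oxygen on an sp2 carbon whose breaking π bond lies outside the new ring (7-exo-trig addition followed by loss of fluoride), and the C2–C1′ axis needs only a modest twist that still allows the conjugation stabilising the adduct. No stereocentre is formed, and C2″ keeps its (S) configuration because its C–O bond is never broken. The step needs selectivity between the two alkoxides and between C2′ and C2: the tertiary alkoxide would have to close an eight-membered ring and is hindered, addition of the secondary alkoxide to C2 would be a 5-endo-trig closure, and addition of the tertiary one to C2 is reversible whereas loss of fluoride is not, so the equilibria should drain into 23. The C4′ silyl ether is meta to fluorine and hardly affects the adduct, but it must stay on, because a C4′ phenoxide would push electron density into the chromone and stop the reaction; hence only a slight excess of a non-nucleophilic base is used, without crown ether or polar aprotic cosolvent, so that the KF formed stays insoluble. The C5 oxygen is kept as its methyl ether at this stage for the same reason.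

Step 12
Reactants: 23 dimethoxy oxepinoflavone carbinol
Product: 24 C5-hydroxy oxepinoflavone carbinol
Conditions: MgI2·OEt2 (3 equiv), THF, 60 °C; then aq. NH4Cl
Reagents that add atoms: none
Why: Chelation-controlled demethylation: magnesium bridges the C4 carbonyl oxygen and the C5 methoxy oxygen, and iodide attacks that methyl group. The C7 methyl ether, the ring-D ether and the silyl ether cannot chelate and should remain.

Step 13
Reactants: 24 C5-hydroxy oxepinoflavone carbinol
Product: 25 isopropenyl oxepinoflavone
Conditions: Burgess reagent (MeO2CN(−)SO2N(+)Et3, 2.5 equiv), toluene, 60 °C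
Reagents that add atoms: none
Why: Burgess dehydration by syn elimination of the sulfamate ester of the tertiary alcohol. Six methyl hydrogens compete with one hindered methine hydrogen on the ether-bearing C2″, so the isopropenyl isomer should dominate, as in the dehydration of related 2-(2-hydroxypropan-2-yl) cyclic aryl ethers. The chelated C5 hydroxyl is a poor nucleophile and C2″ is untouched.

Step 14
Reactants: 25 isopropenyl oxepinoflavone
Product: 26 triethylsilyl peroxide
Conditions: Co(acac)2 (10 mol %), O2 (1 atm), Et3SiH, ClCH2CH2Cl, rt
Reagents that add atoms: dioxygen, O=O; triethylsilane, CC[SiH](CC)CC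
Why: Mukaiyama–Isayama silylperoxidation: a cobalt hydride transfers a hydrogen atom to the terminal CH2, the tertiary radical is trapped by O2 and the peroxide is silylated, giving the Markovnikov product. The 1,1-disubstituted terminal alkene is more accessible than the twisted 1,2-disubstituted alkene on C6, which is shielded by two ortho substituents. C3″ carries two methyl groups, so no stereocentre is formed.

Step 15
Reactants: 26 triethylsilyl peroxide
Product: 27 target hydroperoxide
Conditions: HF·pyridine, THF–pyridine, 0 °C → rt
Reagents that add atoms: none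
Why: Fluoride-driven cleavage of both Si–O bonds (peroxide oxygen and C4′ oxygen) under non-reducing, non-basic conditions, which the hydroperoxide, the alkene and the chromone should tolerate.

## Compound list

1 | (S)-5-oxotetrahydrofuran-2-carboxylic acid | O=C1CC[C@@H](C(=O)O)O1 | starting material
2 | ethyl (S)-5-oxotetrahydrofuran-2-carboxylate | O=C1CC[C@@H](C(=O)OCC)O1 | intermediate
3 | (S)-5-acetyldihydrofuran-2(3H)-one (methyl ketone, not isolated) | O=C1CC[C@@H](C(C)=O)O1 | intermediate
4 | (S)-5-(2-hydroxypropan-2-yl)dihydrofuran-2(3H)-one | O=C1CC[C@@H](C(C)(C)O)O1 | intermediate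
5 | (S)-5-[2-(triethylsilyloxy)propan-2-yl]dihydrofuran-2(3H)-one | O=C1CC[C@@H](C(C)(C)O[Si](CC)(CC)CC)O1 | intermediate
6 | 4-hydroxy-2,6-dimethoxybenzaldehyde | COc1cc(O)cc(OC)c1C=O | starting material
7 | 2,6-dimethoxy-4-(methoxymethoxy)benzaldehyde | COCOc1cc(OC)c(C=O)c(OC)c1 | intermediate
8 | isobutyltriphenylphosphonium bromide | CC(C)C[P+](c1ccccc1)(c1ccccc1)c1ccccc1.[Br-] | starting material
9 | (2-methylpropylidene)triphenylphosphorane (ylide, not isolated) | CC(C)C=P(c1ccccc1)(c1ccccc1)c1ccccc1 | intermediate
10 | 1,3-dimethoxy-5-(methoxymethoxy)-2-[(Z)-3-methylbut-1-en-1-yl]benzene (main component of the crude alkene, not isolated) | COCOc1cc(OC)c(/C=C\C(C)C)c(OC)c1 | intermediate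
11 | 1,3-dimethoxy-5-(methoxymethoxy)-2-[(E)-3-methylbut-1-en-1-yl]benzene | COCOc1cc(OC)c(/C=C/C(C)C)c(OC)c1 | intermediate
12 | {2,4-dimethoxy-6-(methoxymethoxy)-3-[(E)-3-methylbut-1-en-1-yl]phenyl}lithium (not isolated) | [Li]c1c(OCOC)cc(OC)c(/C=C/C(C)C)c1OC | intermediate
13 | (S)-1-{2,4-dimethoxy-6-(methoxymethoxy)-3-[(E)-3-methylbut-1-en-1-yl]phenyl}-4-hydroxy-5-methyl-5-(triethylsilyloxy)hexan-1-one | COCOc1cc(OC)c(/C=C/C(C)C)c(OC)c1C(=O)CC[C@@H](C(C)(C)O[Si](CC)(CC)CC)O | intermediate
14 | (S)-4,5-dihydroxy-1-{6-hydroxy-2,4-dimethoxy-3-[(E)-3-methylbut-1-en-1-yl]phenyl}-5-methylhexan-1-one (triol, not isolated) | COc1cc(O)c(C(=O)CC[C@@H](C(C)(C)O)O)c(OC)c1/C=C/C(C)C | intermediate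
15 | 1-{6-hydroxy-2,4-dimethoxy-3-[(E)-3-methylbut-1-en-1-yl]phenyl}-3-[(S)-2,2,5,5-tetramethyl-1,3-dioxolan-4-yl]propan-1-one | COc1cc(O)c(C(=O)CC[C@@H]2OC(C)(C)OC2(C)C)c(OC)c1/C=C/C(C)C | intermediate
16 | 2-fluoro-4-hydroxybenzoic acid | O=C(O)c1ccc(O)cc1F | starting material
17 | triisopropylsilyl 2-fluoro-4-(triisopropylsilyloxy)benzoate (not isolated) | CC(C)[Si](OC(=O)c1ccc(O[Si](C(C)C)(C(C)C)C(C)C)cc1F)(C(C)C)C(C)C | intermediate
18 | 2-fluoro-4-(triisopropylsilyloxy)benzoic acid | O=C(O)c1ccc(O[Si](C(C)C)(C(C)C)C(C)C)cc1F | intermediate
19 | 2-fluoro-4-(triisopropylsilyloxy)benzoyl chloride (not isolated) | O=C(Cl)c1ccc(O[Si](C(C)C)(C(C)C)C(C)C)cc1F | intermediate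
20 | 3,5-dimethoxy-4-[(E)-3-methylbut-1-en-1-yl]-2-{3-[(S)-2,2,5,5-tetramethyl-1,3-dioxolan-4-yl]propanoyl}phenyl 2-fluoro-4-(triisopropylsilyloxy)benzoate | COc1cc(OC(=O)c2ccc(O[Si](C(C)C)(C(C)C)C(C)C)cc2F)c(C(=O)CC[C@@H]2OC(C)(C)OC2(C)C)c(OC)c1/C=C/C(C)C | intermediate
21 | 1-[2-fluoro-4-(triisopropylsilyloxy)phenyl]-3-{6-hydroxy-2,4-dimethoxy-3-[(E)-3-methylbut-1-en-1-yl]phenyl}-2-{[(S)-2,2,5,5-tetramethyl-1,3-dioxolan-4-yl]methyl}propane-1,3-dione (epimers at C2 and enol forms, not isolated) | COc1cc(O)c(C(=O)C(C[C@@H]2OC(C)(C)OC2(C)C)C(=O)c2ccc(O[Si](C(C)C)(C(C)C)C(C)C)cc2F)c(OC)c1/C=C/C(C)C | intermediate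
22 | 3-[(S)-2,3-dihydroxy-3-methylbutyl]-2-[2-fluoro-4-(triisopropylsilyloxy)phenyl]-5,7-dimethoxy-6-[(E)-3-methylbut-1-en-1-yl]-4H-chromen-4-one (precursor of the key step) | COc1cc2oc(-c3ccc(O[Si](C(C)C)(C(C)C)C(C)C)cc3F)c(C[C@@H](C(C)(C)O)O)c(=O)c2c(OC)c1/C=C/C(C)C | intermediate
23 | dimethoxy oxepinoflavone carbinol: 5,7-dimethoxy-6-[(E)-3-methylbut-1-en-1-yl]-4′-(triisopropylsilyloxy)flavone in which C3 and the C2′ oxygen are joined by C1″H2–C2″H[C(CH3)2OH] (ring D), (S) at C2″ | COc1cc2oc3c(c(=O)c2c(OC)c1/C=C/C(C)C)C[C@@H](C(C)(C)O)Oc1cc(O[Si](C(C)C)(C(C)C)C(C)C)ccc1-3 | intermediate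
24 | C5-hydroxy oxepinoflavone carbinol: as 23 but with a free C5 hydroxyl (C7 still OMe), (S) at C2″ | COc1cc2oc3c(c(=O)c2c(O)c1/C=C/C(C)C)C[C@@H](C(C)(C)O)Oc1cc(O[Si](C(C)C)(C(C)C)C(C)C)ccc1-3 | intermediate
25 | isopropenyl oxepinoflavone: as 24 but with prop-1-en-2-yl on C2″ in place of the carbinol, (S) at C2″ | COc1cc2oc3c(c(=O)c2c(O)c1/C=C/C(C)C)C[C@@H](C(C)=C)Oc1cc(O[Si](C(C)C)(C(C)C)C(C)C)ccc1-3 | intermediate
26 | triethylsilyl peroxide: as 24 but with C(CH3)2–O–O–SiEt3 on C2″, (S) at C2″ | COc1cc2oc3c(c(=O)c2c(O)c1/C=C/C(C)C)C[C@@H](C(C)(C)OO[Si](CC)(CC)CC)Oc1cc(O[Si](C(C)C)(C(C)C)C(C)C)ccc1-3 | intermediate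
27 | target: 5,4′-dihydroxy-7-methoxy-6-[(E)-3-methylbut-1-en-1-yl]flavone in which C3 and the C2′ oxygen are joined by C1″H2–C2″H[C(CH3)2OOH] (ring D), (S) at C2″ | COc1cc2oc3c(c(=O)c2c(O)c1/C=C/C(C)C)C[C@@H](C(C)(C)OO)Oc1cc(O)ccc1-3 | target

## Step count and risks

Total: 15 steps. Longest linear sequence: 12 steps (1, 2, 3, 6, 7, 9, 10, 11, 12, 13, 14, 15, from lactone acid 1).

**Step 11 (key step).**
- Risk: addition at C2′ may be slow because ring B is twisted against the chromone and the carbonyl activates only through C2=C3. Transfer of the C4′ silyl group to an alkoxide could then compete, and the resulting phenoxide would deactivate ring B. Reversible alkoxide addition at C2 with opening of the pyranone could also compete.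
- Fallback: make the same C2′–O bond by copper catalysis on the bromide, which does not depend on the electron demand of ring B. It sets out from 15. Commercial 2-bromo-4-hydroxybenzoic acid is silylated as in step 8 to triisopropylsilyl 2-bromo-4-(triisopropylsilyloxy)benzoate F1 and hydrolysed to 2-bromo-4-(triisopropylsilyloxy)benzoic acid F2. Esterification with 15 (EDC·HCl, DMAP, CH2Cl2) should give the bromo aryl ester F3. LiN(SiMe3)2 and then aqueous HCl in MeOH, as in step 10, should lead through the bromo 1,3-diketone F4 to the 2′-bromoflavone diol F5. CuI (10 mol %), 3,4,7,8-tetramethyl-1,10-phenanthroline and Cs2CO3 in toluene at 110 °C should then close ring D at the secondary hydroxyl and return to the route at 23.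

**Step 14.**
- Risk: hydrogen-atom transfer to the C6 alkenyl group (giving a benzylic radical) may compete with transfer to the isopropenyl group. The C5-hydroxy/C4-carbonyl chelate may also bind cobalt and stall the cycle.
- Fallback: an ionic route from 24 that also bypasses step 13. Acid-catalysed perhydrolysis of the tertiary alcohol (50% aq. H2O2 in excess, H2SO4 cat., Et2O–THF, 0 °C) should give the silyl-protected hydroperoxide F6 through the tertiary cation, without breaking the C2″–O bond. HF·pyridine as in step 15 then returns to the route at 27.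

**Step 10.**
- Risk: if the base stage is warmed, the lithium diketonate may cyclise onto the fluoroarene through its enolate oxygen, closing a chromone in the wrong sense. In the acid stage, early loss of the acetonide may let the C2″ hydroxyl add to a carbonyl and dehydrate to a dihydrofuran before the pyranone has formed. Acid may also erode the silyl ether.
- Fallback: separate ring closure from deprotection. It sets out from 21, isolated after a cold acetic acid quench of the base stage. TsOH (cat.) in toluene under Dean–Stark conditions should close the pyranone with the diol still masked, giving the acetonide flavone F7. Hydrolysis in 80% aq. AcOH at 40 °C then releases the diol and returns to the route at 22.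

**Step 6.**
- Risk: the hindered, strongly basic aryllithium 12 may abstract a proton from the α-CH2 of lactone 5 instead of adding, returning arene 11 and lactone enolate.
- Fallback: use a less acidic, non-cyclic acyl donor. It sets out from 4. Me3Al and MeNHOMe·HCl in CH2Cl2 open the lactone to (S)-4,5-dihydroxy-N-methoxy-N,5-dimethylhexanamide F8. 2,2-Dimethoxypropane with PPTS gives (S)-N-methoxy-N-methyl-3-(2,2,5,5-tetramethyl-1,3-dioxolan-4-yl)propanamide F9. Addition of 12 at −78 °C should give the MOM-protected acetonide ketone F10 through the stable chelated adduct. The conditions of step 7 (methanolic HCl, then 2,2-dimethoxypropane) pass through triol 14 and return to the route at 15.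

**Step 2.**
- Risk: chemoselectivity may be lost, with the Grignard reagent attacking the lactone carbonyl, or the second addition may be incomplete and leave ketone 3.
- Fallback: add the two methyl groups in separate steps, each selective by the reactivity order acid chloride > ketone > lactone. It sets out from 1. (COCl)2 with catalytic DMF gives (S)-5-oxotetrahydrofuran-2-carbonyl chloride F11. Me2CuLi in Et2O at −78 °C should stop at ketone 3, which is isolated here. MeMgBr with anhydrous CeCl3 in THF at −78 °C should add to the ketone only and return to the route at 4.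

## Further compounds

F1 | step 11 | triisopropylsilyl 2-bromo-4-(triisopropylsilyloxy)benzoate | CC(C)[Si](OC(=O)c1ccc(O[Si](C(C)C)(C(C)C)C(C)C)cc1Br)(C(C)C)C(C)C
F2 | step 11 | 2-bromo-4-(triisopropylsilyloxy)benzoic acid | O=C(O)c1ccc(O[Si](C(C)C)(C(C)C)C(C)C)cc1Br
F3 | step 11 | 3,5-dimethoxy-4-[(E)-3-methylbut-1-en-1-yl]-2-{3-[(S)-2,2,5,5-tetramethyl-1,3-dioxolan-4-yl]propanoyl}phenyl 2-bromo-4-(triisopropylsilyloxy)benzoate | COc1cc(OC(=O)c2ccc(O[Si](C(C)C)(C(C)C)C(C)C)cc2Br)c(C(=O)CC[C@@H]2OC(C)(C)OC2(C)C)c(OC)c1/C=C/C(C)C
F4 | step 11 | 1-[2-bromo-4-(triisopropylsilyloxy)phenyl]-3-{6-hydroxy-2,4-dimethoxy-3-[(E)-3-methylbut-1-en-1-yl]phenyl}-2-{[(S)-2,2,5,5-tetramethyl-1,3-dioxolan-4-yl]methyl}propane-1,3-dione | COc1cc(O)c(C(=O)C(C[C@@H]2OC(C)(C)OC2(C)C)C(=O)c2ccc(O[Si](C(C)C)(C(C)C)C(C)C)cc2Br)c(OC)c1/C=C/C(C)C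
F5 | step 11 | 2-[2-bromo-4-(triisopropylsilyloxy)phenyl]-3-[(S)-2,3-dihydroxy-3-methylbutyl]-5,7-dimethoxy-6-[(E)-3-methylbut-1-en-1-yl]-4H-chromen-4-one | COc1cc2oc(-c3ccc(O[Si](C(C)C)(C(C)C)C(C)C)cc3Br)c(C[C@@H](C(C)(C)O)O)c(=O)c2c(OC)c1/C=C/C(C)C
F6 | step 14 | silyl-protected hydroperoxide: compound 27 with a triisopropylsilyl group on the C4′ oxygen, (S) at C2″ | COc1cc2oc3c(c(=O)c2c(O)c1/C=C/C(C)C)C[C@@H](C(C)(C)OO)Oc1cc(O[Si](C(C)C)(C(C)C)C(C)C)ccc1-3
F7 | step 10 | 2-[2-fluoro-4-(triisopropylsilyloxy)phenyl]-5,7-dimethoxy-6-[(E)-3-methylbut-1-en-1-yl]-3-{[(S)-2,2,5,5-tetramethyl-1,3-dioxolan-4-yl]methyl}-4H-chromen-4-one | COc1cc2oc(-c3ccc(O[Si](C(C)C)(C(C)C)C(C)C)cc3F)c(C[C@@H]3OC(C)(C)OC3(C)C)c(=O)c2c(OC)c1/C=C/C(C)C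
F8 | step 6 | (S)-4,5-dihydroxy-N-methoxy-N,5-dimethylhexanamide | CON(C)C(=O)CC[C@@H](C(C)(C)O)O
F9 | step 6 | (S)-N-methoxy-N-methyl-3-(2,2,5,5-tetramethyl-1,3-dioxolan-4-yl)propanamide | CON(C)C(=O)CC[C@@H]1OC(C)(C)OC1(C)C
F10 | step 6 | 1-{2,4-dimethoxy-6-(methoxymethoxy)-3-[(E)-3-methylbut-1-en-1-yl]phenyl}-3-[(S)-2,2,5,5-tetramethyl-1,3-dioxolan-4-yl]propan-1-one | COCOc1cc(OC)c(/C=C/C(C)C)c(OC)c1C(=O)CC[C@@H]1OC(C)(C)OC1(C)C
F11 | step 2 | (S)-5-oxotetrahydrofuran-2-carbonyl chloride | O=C1CC[C@@H](C(=O)Cl)O1
A1 | alternative 1 | 5-hydroxy-7-methoxy-6-[(E)-3-methylbut-1-en-1-yl] tetracycle with isopropenyl group on C2″ and silylated C4′ phenol, (S) at C2″ (constitution of compound 25) | COc1cc2oc3c(c(=O)c2c(O)c1/C=C/C(C)C)C[C@@H](C(C)=C)Oc1cc(O[Si](C(C)C)(C(C)C)C(C)C)ccc1-3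
A2 | alternative 1 | 6-(diazoacetyl)-4H-pyran-4-one carrying ring B on C2 and the isopropenyl-substituted oxepine bridge from C3 to the C2′ oxygen, C4′ silyl ether, (S) | O=c1cc(C(=O)C=[N+]=[N-])oc2c1C[C@@H](C(C)=C)Oc1cc(O[Si](C(C)C)(C(C)C)C(C)C)ccc1-2
A3 | alternative 1 | (E)-1-methoxy-5-methylhex-3-en-1-yne | COC#C/C=C/C(C)C
A4 | alternative 2 | ring-D cyclic 1,3-diketone (drawn as its enol) bearing the ring-A aroyl group, C4′ MOM ether and C3″ triethylsilyl ether, (S) | COc1cc(O)c(C(=O)C2=C(O)c3ccc(OCOC)cc3O[C@H](C(C)(C)O[Si](CC)(CC)CC)C2)c(OC)c1/C=C/C(C)C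
A5 | alternative 2 | (S)-4-[2-bromo-5-(methoxymethoxy)phenoxy]-1-{6-hydroxy-2,4-dimethoxy-3-[(E)-3-methylbut-1-en-1-yl]phenyl}-5-methyl-5-(triethylsilyloxy)hexan-1-one | COc1cc(O)c(C(=O)CC[C@@H](C(C)(C)O[Si](CC)(CC)CC)Oc2cc(OCOC)ccc2Br)c(OC)c1/C=C/C(C)C
A6 | alternative 3 | 5,7-dimethoxy tetracycle with triethylsilylated C3″ carbinol and triisopropylsilylated C4′ phenol, (S) at C2″ | COc1cc2oc3c(c(=O)c2c(OC)c1/C=C/C(C)C)C[C@@H](C(C)(C)O[Si](CC)(CC)CC)Oc1cc(O[Si](C(C)C)(C(C)C)C(C)C)ccc1-3
A7 | alternative 3 | 2-ethynyl-5,7-dimethoxy-6-[(E)-3-methylbut-1-en-1-yl]-4H-chromen-4-one carrying on C3 the (S)-CH2–CH[O–CH=CH–C(OSi(i-Pr)3)=CH2]–C(CH3)2OSiEt3 chain | COc1cc2oc(C#C)c(C[C@@H](C(C)(C)O[Si](CC)(CC)CC)O/C=C/C(=C)O[Si](C(C)C)(C(C)C)C(C)C)c(=O)c2c(OC)c1/C=C/C(C)C
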